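The C5 and C8 phenols are traced back to methyl ethers by way of the 5,8-quinone, and the aryl–acyl bond C6–C(=O) is then cut to a C6 aryllithium and the Weinreb amide of 3-phenylpropanoic acid.
The pyran ring is cut last, at C3–C4 and O1–C2. In chromene numbering (O1, C2 … C8a) the unit C4a–C4 next to C8a–O1 is a latent salicylaldehyde, and C3–C2 with its two methyl groups is a 2-methylprop-1-enyl unit.
Forward: 1,2,3,5-tetramethoxybenzene is formylated and the crowded ortho ether is cleaved; the pyran ring, the only ring made, closes in step 3; the chain is joined at C6 in step 5; oxidation to the quinone and reduction finish the route.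
Stereochemistry: the target has no stereocentre and its one alkene is held cis inside the pyran ring, so nothing has to be controlled.

Key step: step 3

Remark: 1,2,3,5-tetramethoxybenzene is taken as a purchasable arene, and the target is taken as the achiral chromene drawn by the SMILES.

Step 1
Reactants: 1 1,2,3,5-tetramethoxybenzene
Product: 3 2,3,4,6-tetramethoxybenzaldehyde, via aryl iminium chloride 2 (not isolated)
Conditions: POCl3 (1.5 equiv), DMF, 0 °C to 60 °C; then H2O
Reagents that add atoms: N,N-dimethylformamide, CN(C)C=O; water, O
Why: Vilsmeier–Haack formylation: the chloroiminium ion made from DMF and POCl3 attacks one of the two equivalent free positions of 1 (each ortho to two methoxy groups and para to a third), and water hydrolyses iminium salt 2 to the aldehyde, whose deactivated ring should not react a second time.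

Step 2
Reactants: 3 2,3,4,6-tetramethoxybenzaldehyde
Product: 5 2-hydroxy-3,4,6-trimethoxybenzaldehyde, via aryloxydichloroborane 4 (not isolated)
Conditions: BCl3 (1.1 equiv), CH2Cl2, −78 °C to 0 °C; then H2O
Reagents that add atoms: none
Why: Chelation-directed ortho-demethylation of an aryl methyl ether by BCl3: of the two ethers beside the formyl group (benzaldehyde numbering) the C2 methoxy, wedged between the carbonyl and the C3 methoxy and twisted out of the ring plane, is the more basic and more strained one, so boron should bridge it to the carbonyl oxygen and chloride should take its methyl group, while chelate 4 ties up the carbonyl and the single equivalent of reagent so that the C6 ether survives until aqueous work-up.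

Step 3
Reactants: 5 2-hydroxy-3,4,6-trimethoxybenzaldehyde; 6 2-methylprop-1-enylboronic acid
Product: 10 5,7,8-trimethoxy-2,2-dimethyl-2H-chromene, via iminium phenolate 7 (not isolated), via allylic amine 8 (not isolated), via ortho-quinone methide 9 (not isolated)
Conditions: 6 (1.5 equiv), Bn2NH (40 mol%), 1,4-dioxane, 90 °C
Reagents that add atoms: none
Why: Dibenzylamine condenses with the formyl group of 5 to iminium phenolate 7, whose phenolate oxygen binds the boron of 6, and the ate complex so formed passes the 2-methylprop-1-enyl group to the iminium carbon from within, making the C3–C4 bond of allylic amine 8 (Petasis borono-Mannich reaction). At 90 °C the benzylic amine, pushed out by the ortho phenol and by the ortho and para methoxy groups, leaves again, and the ortho-quinone methide 9 that results is a 1-oxatriene which forms the O1–C2 bond by thermal disrotatory oxa-6π electrocyclisation, closing the six-membered 2H-pyran ring and restoring the benzene ring. The closest known reaction type is the secondary-amine-promoted condensation of salicylaldehydes with alkenylboronic acids to 2H-chromenes. No stereocentre results, because the carbon that is stereogenic in 8 becomes trigonal in 9 and C2 carries two identical methyl groups. The step needs a single regiochemical outcome, closure onto the oxygen that becomes O1 and not onto the one at C5, and the substrate secures it since only the former is a free phenol able to bind boron and to form the quinone methide, the latter being a methyl ether. The C3–C4 alkene arrives directly at the chromene oxidation level, so the electron-rich arene never meets a dehydrogenating agent.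

Step 4
Reactants: 11 3-phenylpropanoyl chloride
Product: 12 N-methoxy-N-methyl-3-phenylpropanamide
Conditions: MeNH(OMe)·HCl (1.1 equiv), K2CO3 (2.5 equiv), EtOAc/H2O, 0 °C to rt
Reagents that add atoms: N,O-dimethylhydroxylamine hydrochloride, CNOC.Cl
Why: Schotten–Baumann N-acylation: the hydroxylamine set free by carbonate in the two-phase mixture should attack the acid chloride far faster than water does and give the Weinreb amide.

Step 5
Reactants: 10 5,7,8-trimethoxy-2,2-dimethyl-2H-chromene; 12 N-methoxy-N-methyl-3-phenylpropanamide
Product: 15 3-phenyl-1-(5,7,8-trimethoxy-2,2-dimethyl-2H-chromen-6-yl)propan-1-one, via aryllithium 13 (not isolated), via tetrahedral lithium adduct 14 (not isolated)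
Conditions: n-BuLi (1.1 equiv), THF, 0 °C; then 12, −78 °C to 0 °C; then aq NH4Cl
Reagents that add atoms: none
Why: Directed ortho-metalation followed by Weinreb ketone synthesis: C6–H is the only aromatic hydrogen of 10 and lies between two methoxy groups that both hold lithium, so n-BuLi should give 13 at that carbon alone, and addition of 13 to 12 should stop at the N,O-chelated adduct 14, which releases the ketone only on work-up.

Step 6
Reactants: 15 3-phenyl-1-(5,7,8-trimethoxy-2,2-dimethyl-2H-chromen-6-yl)propan-1-one
Product: 16 7-methoxy-2,2-dimethyl-6-(3-phenylpropanoyl)-2H-chromene-5,8-dione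
Conditions: (NH4)2Ce(NO3)6 (2.5 equiv), MeCN/H2O, 0 °C, short reaction time
Reagents that add atoms: water, O
Why: Oxidative demethylation of a para-dimethoxyarene to a para-quinone by tetravalent cerium: the C5 and C8 ethers are the only para-related oxygen pair on the ring, so one-electron oxidation of the arene, attack of water at C5 and C8 and loss of two molecules of methanol should lead to the 5,8-quinone, with the C7 methoxy kept as a vinylogous ester and the ketone and the pyran alkene left untouched at 0 °C.

Step 7
Reactants: 16 7-methoxy-2,2-dimethyl-6-(3-phenylpropanoyl)-2H-chromene-5,8-dione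
Product: 17 Flemistrictin D [1-(5,8-dihydroxy-7-methoxy-2,2-dimethyl-2H-chromen-6-yl)-3-phenylpropan-1-one]
Conditions: Na2S2O4 (excess), EtOAc/H2O, rt, under argon
Reagents that add atoms: none
Why: Dithionite reduction of a quinone to its hydroquinone: the electron-poor acylquinone should take up two electrons and two protons within minutes while the ketone and the alkene are inert to Na2S2O4, and the hydrogen bond from the C5 hydroxyl to the acyl carbonyl should steady the product against air.

Compound list
1 | 1,2,3,5-tetramethoxybenzene | COc1cc(OC)c(OC)c(OC)c1 | starting material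
2 | N,N-dimethyl-1-(2,3,4,6-tetramethoxyphenyl)methaniminium chloride | COc1cc(OC)c(C=[N+](C)C)c(OC)c1OC.[Cl-] | intermediate
3 | 2,3,4,6-tetramethoxybenzaldehyde | COc1cc(OC)c(C=O)c(OC)c1OC | intermediate
4 | dichloro(2-formyl-3,5,6-trimethoxyphenoxy)borane | COc1cc(OC)c(C=O)c(OB(Cl)Cl)c1OC | intermediate
5 | 2-hydroxy-3,4,6-trimethoxybenzaldehyde | COc1cc(OC)c(C=O)c(O)c1OC | intermediate
6 | 2-methylprop-1-enylboronic acid | CC(C)=CB(O)O | starting material
7 | 2-[(dibenzyliminio)methyl]-3,5,6-trimethoxyphenolate | COc1cc(OC)c(C=[N+](Cc2ccccc2)Cc2ccccc2)c([O-])c1OC | intermediate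
8 | 2-[1-(dibenzylamino)-3-methylbut-2-en-1-yl]-3,5,6-trimethoxyphenol (racemic) | COc1cc(OC)c(C(C=C(C)C)N(Cc2ccccc2)Cc2ccccc2)c(O)c1OC | intermediate
9 | 2,3,5-trimethoxy-6-(3-methylbut-2-en-1-ylidene)cyclohexa-2,4-dien-1-one | COC1=C(OC)C(=O)C(=CC=C(C)C)C(OC)=C1 | intermediate
10 | 5,7,8-trimethoxy-2,2-dimethyl-2H-chromene | COc1cc(OC)c2c(c1OC)OC(C)(C)C=C2 | intermediate
11 | 3-phenylpropanoyl chloride | O=C(Cl)CCc1ccccc1 | starting material
12 | N-methoxy-N-methyl-3-phenylpropanamide | CON(C)C(=O)CCc1ccccc1 | intermediate
13 | (5,7,8-trimethoxy-2,2-dimethyl-2H-chromen-6-yl)lithium | [Li]c1c(OC)c2C=CC(C)(C)Oc2c(OC)c1OC | intermediate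
14 | lithium 1-[methoxy(methyl)amino]-3-phenyl-1-(5,7,8-trimethoxy-2,2-dimethyl-2H-chromen-6-yl)propan-1-olate (racemic) | [Li+].[O-]C(CCc1ccccc1)(N(C)OC)c1c(OC)c2C=CC(C)(C)Oc2c(OC)c1OC | intermediate
15 | 3-phenyl-1-(5,7,8-trimethoxy-2,2-dimethyl-2H-chromen-6-yl)propan-1-one | COc1c(C(=O)CCc2ccccc2)c(OC)c2C=CC(C)(C)Oc2c1OC | intermediate
16 | 7-methoxy-2,2-dimethyl-6-(3-phenylpropanoyl)-2H-chromene-5,8-dione | COC1=C(C(=O)CCc2ccccc2)C(=O)C2=C(OC(C)(C)C=C2)C1=O | intermediate
17 | Flemistrictin D, 1-(5,8-dihydroxy-7-methoxy-2,2-dimethyl-2H-chromen-6-yl)-3-phenylpropan-1-one | COc1c(O)c2c(c(O)c1C(=O)CCc1ccccc1)C=CC(C)(C)O2 | target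

Total step count: 7.
Longest linear sequence: 6 steps (steps 1, 2, 3, 5, 6 and 7 from 1); step 4 is a one-step side branch.

Steps most likely to fail

Step 3. The formyl group of 5 sits between a methoxy group and a hydrogen-bonded hydroxyl on a ring with three donor oxygens, so iminium formation may be slow and protodeboronation of 6 may outrun the alkenyl transfer. The fallback sets out from 5 and comes back at 10. Aldehyde 5 would be treated with 2-methylprop-1-enylmagnesium bromide (3 equiv, THF, 0 °C; the first equivalent only forms the magnesium phenoxide) to give racemic 2-(1-hydroxy-3-methylbut-2-en-1-yl)-3,5,6-trimethoxyphenol F1. Brief warming of F1 in toluene over MgSO4 with a trace of pyridinium para-toluenesulfonate should dehydrate this electron-rich ortho-hydroxybenzylic alcohol to the same ortho-quinone methide 9, which closes to 10.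

Step 6. The acyl group makes the arene harder to oxidise, so attack of the oxidant on the pyran alkene or over-oxidation may compete, and the electron-poor acylquinone may lose its C7 methoxy group by addition of water. The fallback sets out from 10 and comes back at 17, with the oxidation moved to the stage at which the ring is most electron-rich and carries no acyl group. Chromene 10 would be oxidised with (NH4)2Ce(NO3)6 in MeCN/H2O at 0 °C to 7-methoxy-2,2-dimethyl-2H-chromene-5,8-dione F2 and reduced with Na2S2O4 to 7-methoxy-2,2-dimethyl-2H-chromene-5,8-diol F3. Protection with MOMCl and iPr2NEt in CH2Cl2 would give 7-methoxy-5,8-bis(methoxymethoxy)-2,2-dimethyl-2H-chromene F4. Lithiation with n-BuLi at C6, now flanked by a methoxymethoxy and a methoxy group, would give [7-methoxy-5,8-bis(methoxymethoxy)-2,2-dimethyl-2H-chromen-6-yl]lithium F5. Addition of F5 to 12 would pass through lithium 1-[methoxy(methyl)amino]-1-[7-methoxy-5,8-bis(methoxymethoxy)-2,2-dimethyl-2H-chromen-6-yl]-3-phenylpropan-1-olate F6 and give, on work-up, 1-[7-methoxy-5,8-bis(methoxymethoxy)-2,2-dimethyl-2H-chromen-6-yl]-3-phenylpropan-1-one F7. Acetal cleavage with HCl in MeOH at 40 °C would then free both phenols and give 17 without any late oxidation.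

Step 5. The hindered and basic aryllithium 13 may deprotonate amide 12 at its α-carbon instead of adding to it, which would return 10 after work-up. The fallback sets out from 10 (through 13) and comes back at 15. Aryllithium 13 would be added at −78 °C to 3-phenylpropanal, a far better electrophile, to give racemic 3-phenyl-1-(5,7,8-trimethoxy-2,2-dimethyl-2H-chromen-6-yl)propan-1-ol F8. Oxidation of F8 with Dess–Martin periodinane (NaHCO3, CH2Cl2, rt) should give ketone 15.

Further compounds
F1 | step 3 | 2-(1-hydroxy-3-methylbut-2-en-1-yl)-3,5,6-trimethoxyphenol (racemic) | COc1cc(OC)c(C(O)C=C(C)C)c(O)c1OC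
F2 | step 6 | 7-methoxy-2,2-dimethyl-2H-chromene-5,8-dione | COC1=CC(=O)C2=C(OC(C)(C)C=C2)C1=O
F3 | step 6 | 7-methoxy-2,2-dimethyl-2H-chromene-5,8-diol | COc1cc(O)c2C=CC(C)(C)Oc2c1O
F4 | step 6 | 7-methoxy-5,8-bis(methoxymethoxy)-2,2-dimethyl-2H-chromene | COCOc1cc(OC)c(OCOC)c2OC(C)(C)C=Cc12
F5 | step 6 | [7-methoxy-5,8-bis(methoxymethoxy)-2,2-dimethyl-2H-chromen-6-yl]lithium | [Li]c1c(OC)c(OCOC)c2OC(C)(C)C=Cc2c1OCOC
F6 | step 6 | lithium 1-[methoxy(methyl)amino]-1-[7-methoxy-5,8-bis(methoxymethoxy)-2,2-dimethyl-2H-chromen-6-yl]-3-phenylpropan-1-olate (racemic) | [Li+].[O-]C(CCc1ccccc1)(N(C)OC)c1c(OC)c(OCOC)c2OC(C)(C)C=Cc2c1OCOC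
F7 | step 6 | 1-[7-methoxy-5,8-bis(methoxymethoxy)-2,2-dimethyl-2H-chromen-6-yl]-3-phenylpropan-1-one | COCOc1c(C(=O)CCc2ccccc2)c(OC)c(OCOC)c2OC(C)(C)C=Cc12
F8 | step 5 | 3-phenyl-1-(5,7,8-trimethoxy-2,2-dimethyl-2H-chromen-6-yl)propan-1-ol (racemic) | COc1c(C(O)CCc2ccccc2)c(OC)c2C=CC(C)(C)Oc2c1OC
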